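**Watch the excess.** I decided that in a repeat of dusk I would follow the excess of X over J after the temperature change, not the yield.

| flask | G | D | E | temperature | remark | time |
|---|---|---|---|---|---|---|
| Sunday's | 14 mM | 14 mM | 33.6 mM | 65 °C | run made earlier |  |
| Thursday's | 21 mM | 21 mM | 33.6 mM | 100 °C | run made earlier |  |
| Monday's | 28 mM | 28 mM | 50 mM | 65 °C | run made earlier |  |
| dawn | 28 mM | 28 mM | 33.6 mM | 100 °C |  | 8.0 min |
| dusk | 28 mM | 28 mM | 33.6 mM |  | at 70 °C until 1.5 min, from then on at 130 °C | 8.0 min |
| winter | 28 mM | 28 mM | 33.6 mM | 70 °C |  | 8.0 min |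
| autumn | 28 mM | 28 mM | 33.6 mM | 130 °C |  | 8.0 min |

- Sunday's (time / min: X / %, J / %): 3.00: 5.8, 0.2; 5.00: 9.3, 0.9; 8.00: 15.1, 3.7; 15.0: 22.1, 4.3; 25.0: 30.1, 6.7; 30.0: 32.9, 6.5
- Thursday's (time / min: X / %, J / %): 0.417: 9.7, 0.3; 1.33: 20.2, 3.7; 2.50: 28.5, 7.4; 4.00: 33.3, 7.8; 5.00: 33.4, 8.3; 6.00: 34.2, 12.4
- Monday's (time / min: X / %, J / %): 3.00: 8.5, 2.5; 8.00: 19.2, 0.8; 15.0: 27.1, 5.3; 30.0: 36.8, 9.0

(each reading ± 1 percentage point)

- E is single-handed; G and D are mirror images of each other, charged as a racemate, each of them at the stated concentration
- steps that have been proposed: E + G -> X; E + D -> J; X <-> J; E -> Z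
- an excess is the difference of the two amounts in percent of their sum
- an excess is below zero if the other one leads
- the handed part of E does not stay in what it makes, so the products of the two hands are mirror images too

* the best flask by excess of X over J; "all alike" if 1.5 percentage points covers them all (dawn / dusk / winter / autumn / all alike)
* excess of X over J at the end, dawn
* excess of X over J at the end, dusk
* excess of X over J at the end, winter
* excess of X over J at the end, autumn

**Rate of fading.** X and J are mirror images, so X <-> J has an equilibrium constant of one, and the excess is a matter of kinetic, not thermodynamic, control. Once E stops making product, cX + cJ stands while cX − cJ decays first-order with a rate constant f, so the excess shrinks by the factor exp(−f t).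

On Thursday's run at 100 °C, the excess read 58.8 % at 2.50 min and 46.8 % at 6.00 min, so f read 0.0652 min⁻¹, with much scatter and with X and J still reading higher over that stretch. Monday's run at 65 °C, from 15.0 min to 30.0 min, read 0.00687 min⁻¹. That drift lies within the scatter, so I took it as a rough value.

In reciprocal temperature, the step from 100 °C to 130 °C is about 0.7 of the step from 65 °C to 100 °C. Arrhenius extrapolation therefore gave the fade rate, the first-order rate constant of the excess at 130 °C, as 0.315 min⁻¹, a rough estimate.

**Accumulated fading.** I reckoned dusk's product as if made at the change, with the excess Sunday's run read at 30.0 min, 67.0 %. Over the hot stretch of 6.50 min, I reckoned the surviving fraction at 12.9 %, so I expected about 8.64 % in dusk.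

**The forecast.** It named winter and gave 56 % for dawn, 48 % for dusk, 71 % for winter and 46 % for autumn, noting that “The late J rise hints at slow racemisation”. Its dusk figure stands above mine.

**The result.** The best flask was winter: dawn gave 49.8 %, dusk 0.602 %, winter 71.0 % and autumn 0.199 %.

    E + G → X (k = 16.2 M⁻¹ min⁻¹, Ea = 74.0 kJ mol⁻¹)
    E + D → J (k = 2.01 M⁻¹ min⁻¹, Ea = 70.0 kJ mol⁻¹)
    X ⇌ J (k = 0.0230 min⁻¹, Ea = 117 kJ mol⁻¹)
    E → Z (k = 0.110 min⁻¹, Ea = 116 kJ mol⁻¹)
    (constants at 100 °C)

In dusk, the relaxation half-life of X and J at the second temperature was 0.911 min, shorter than the 8.0 min of the run, and the hot stretch held 7.14 such half-lives. My fade rate implied a half-life of 2.20 min, longer than that.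

**Second flask.** In the neighbour flask, dusk stopped at 2.0 min, the hot stretch is 0.500 min, so my fade rate gives 57.2 %. The computed excess there is 54.9 %.

(The numbers in the tables are simulated for an exercise.)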